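Readings and results are calculated with constants of no real substance; the scatter is artificial.

In a one-step world, where each substrate molecule closes to ring by itself, the percent of ring at a given time would not depend on the charge. The readings refuse this: after 20.0 h the south run holds 50.5% ring, south-west 35.9% and east 20.8%.

| flask | substrate | remark | time |
|---|---|---|---|
| south | 4.8 mM | run made earlier |  |
| south-west | 23 mM | run made earlier |  |
| east | 93 mM | run made earlier |  |
| theta | 10 mM |  | 40 h |
| beta | 30 mM |  | 40 h |
| zeta | 20 mM |  | 40 h |
| delta | 6.0 mM |  | 40 h |
| gamma | 80 mM |  | 40 h |

| run | time / h | ring / % | substrate / % |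
|---|---|---|---|
| south | 2.00 | 8.4 | 82.3 |
| south | 5.00 | 20.2 | 65.2 |
| south | 10.0 | 33.2 | 48.1 |
| south | 15.0 | 43.8 | 37.7 |
| south | 20.0 | 50.5 | 29.5 |
| south-west | 2.00 | 7.9 | 62.6 |
| south-west | 5.00 | 15.2 | 41.8 |
| south-west | 10.0 | 23.9 | 29.5 |
| south-west | 15.0 | 29.6 | 24.7 |
| south-west | 20.0 | 35.9 | 22.6 |
| east | 1.50 | 4.0 | 39.6 |
| east | 3.00 | 6.7 | 25.9 |
| east | 6.00 | 9.9 | 19.2 |
| east | 10.0 | 13.9 | 15.4 |
| east | 20.0 | 20.8 | 15.6 |

(scatter of a reading: 0.5 percentage points)

- percent here means substrate units held: one open dimer counts as two
- the numbers in the tables scatter by 0.5 percentage points (one standard deviation)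
- steps under discussion: ring -> over-reaction product; substrate -> ring; 2 substrate <-> open dimer

- the flasks by amount of ring, in percent of the substrate charged, highest first, at 40 h (theta / beta / zeta / delta / gamma)
- the amount of ring, in percent of the substrate charged of the flask you put first, at 40 h
- the amount of ring, in percent of the substrate charged of the flask you put last, at 40 h

So follow one substrate molecule to its fork: it closes to ring, or it pairs with a second substrate into open dimer. At the first reading, divide the ring made by the substrate units gone elsewhere; these are the odds of closing, the selectivity of the fork. Pairing needs a partner and closing does not, so multiply the odds by the charge and expect a constant. Take the south run, where substrate had moved least: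

c* = 4.8 mM × 8.4% / 9.30% = 4.34 mM

Call c* the even-odds charge: the charge c at which a molecule at the start of a flask is as likely to close as to pair. South-west reads 6.16 mM and east 6.60 mM, while the charge goes from 4.8 mM to 93 mM; all of these carry the scatter of the readings.

Pairing looks like a detour: in the east run substrate reads 15.4% and then 15.6% while ring climbs from 13.9% to 20.8%, more than substrate fell, and I read this as open dimer handing substrate back. Now reckon the share that closes at the start of a flask:

p = c* / (c* + c)
delta: p = 41.9%
gamma: p = 5.14%

This share falls as the charge rises, so rank the flasks for 40 h by charge, lowest first, and for the next run, wanting ring, charge delta rather than gamma. This reckoning gives an order, not amounts. The forecast gives both: delta > theta > zeta > beta > gamma, top 64% (60% to 68%), low 33% (30% to 36%). Its ground: “The dimer acts as a reservoir that holds substrate back from cyclising.”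

The flasks give delta > theta > zeta > beta > gamma, with 67.2% ring in delta and 35.6% in gamma, so the forecast's order stands and both amounts lie within its ranges.

    ring → over-reaction product (k = 0.00310 h⁻¹)
    substrate → ring (k = 0.0500 h⁻¹)
    2 substrate ⇌ open dimer (K = 110 M⁻¹, k = 5.30 M⁻¹ h⁻¹)

Reckoned for the start, delta's share is 41.9% and gamma's 5.14%; at 40.0 h delta holds 11.2% in open dimer and gamma 47.6%. Now take the neighbour of delta, charged with 2.4 mM substrate and read at the same time. The neighbour's share at the start is 64.4%, above delta's, and the neighbour holds 5.32% in open dimer and 73.6% ring, against 67.2% in delta.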